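Everything hinges on forming ring C of unit 2 (the apigenin-type half) last, at its O1''–C8a'' bond. C8a'' is the ring A carbon flanking C4a'', which holds the C4'' ketone, so it can enter the synthesis as an aryl bromide ortho to an acyl group. One copper-catalysed intramolecular O-arylation of a 1,3-diketone enolate then makes this aryl ether bond and completes the pyranone, with the C2'' and C3'' aryl groups already attached. The precursor is a 1-(2-bromo-4,6-dialkoxyphenyl)-3-(4-alkoxyphenyl)propane-1,3-dione whose central carbon carries ring B and the finished unit 1. All five phenols are held as benzyl ethers, released finally by neutral hydrogenolysis that spares the C7 methyl ether.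

Key step: step 13

Notation and assumption: unit 1 is the 5-hydroxy-7-methoxyflavone half (O1–C8a, ring B C1'–C6'). Unit 2 is the 3-arylated 5,7-dihydroxy-2-(4-hydroxyphenyl)chromone half (O1''–C8a'', 2-aryl ring C1'''–C6'''). The target SMILES defines no stereo-element, so the C3'–C3'' axis is taken as freely rotating. The sp3 centres that appear on the way are racemic and epimerisable.

Step 1
Reactants: 1 3-bromo-4-hydroxybenzaldehyde
Product: 2 4-(benzyloxy)-3-bromobenzaldehyde
Conditions: BnBr, K2CO3, DMF, rt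
Reagents that add atoms: benzyl bromide BrCc1ccccc1
Why: Williamson ether synthesis on the acidic para-formyl phenol; the benzyl ether withstands every basic, organometallic and mildly acidic step ahead and keeps this oxygen from attacking the side-chain carbonyl groups that will later sit ortho to it.

Step 2
Reactants: 3 2',6'-dihydroxy-4'-methoxyacetophenone
Product: 4 1-[2-(benzyloxy)-6-hydroxy-4-methoxyphenyl]ethan-1-one
Conditions: BnBr (1.05 equiv), K2CO3, acetone, reflux
Reagents that add atoms: benzyl bromide BrCc1ccccc1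
Why: Williamson ether synthesis in which the two hydroxyls are equivalent and the one left after the first alkylation is held in a strong hydrogen bond to the acetyl oxygen, so one equivalent of benzyl bromide should stop at the monoether and leave the phenol needed as O1 of unit 1.

Step 3
Reactants: 2 4-(benzyloxy)-3-bromobenzaldehyde; 4 1-[2-(benzyloxy)-6-hydroxy-4-methoxyphenyl]ethan-1-one
Product: 5 (E)-1-[2-(benzyloxy)-6-hydroxy-4-methoxyphenyl]-3-[4-(benzyloxy)-3-bromophenyl]prop-2-en-1-one
Conditions: KOH, EtOH–H2O, rt; then aq. HCl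
Reagents that add atoms: none
Why: Claisen–Schmidt condensation of a methyl ketone enolate with a non-enolisable aldehyde, where loss of water under equilibrating conditions gives the more stable (E)-enone.

Step 4
Reactants: 5 the (E)-2'-hydroxychalcone
Product: 6 5-(benzyloxy)-2-[4-(benzyloxy)-3-bromophenyl]-7-methoxy-4H-chromen-4-one
Conditions: I2 (10 mol %), DMSO, 125 °C; aq. Na2S2O3 work-up
Reagents that add atoms: none
Why: Iodine-catalysed oxidative cyclisation of a 2'-hydroxychalcone (oxa-Michael closure, then dehydrogenation with DMSO as terminal oxidant) is the standard chalcone-to-flavone conversion and does not touch the aryl bromide or the benzyl ethers.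

Step 5
Reactants: 6 the 3'-bromoflavone; 7 (2-ethoxy-2-oxoethyl)zinc bromide (commercial solution)
Product: 8 ethyl 2-{2-(benzyloxy)-5-[5-(benzyloxy)-7-methoxy-4-oxo-4H-chromen-2-yl]phenyl}acetate
Conditions: Pd2(dba)3 (2 mol %), XPhos (8 mol %), THF, rt to 60 °C
Reagents that add atoms: none
Why: Negishi-type cross-coupling of a Reformatsky reagent (ester α-arylation at zerovalent palladium under nearly neutral conditions) puts the two-carbon side chain on C3' at the only C–Br bond, and the zinc enolate is too mild to add to the vinylogous-ester carbonyl of the chromone.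

Step 6
Reactants: 9 5-bromoresorcinol
Product: 11 2-bromo-4,6-dihydroxybenzaldehyde, via iminium chloride 10 (not isolated)
Conditions: POCl3, DMF, MeCN, 0 to 40 °C; then H2O, 50 °C
Reagents that add atoms: N,N-dimethylformamide CN(C)C=O; water O
Why: Vilsmeier–Haack formylation goes para to one hydroxyl and ortho to the other, as with resorcinol and orcinol, and since these two positions of 9 are equivalent and both adjoin bromine, the 2-bromo-4,6-dioxygenated pattern of ring A is fixed without differentiating any phenol.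

Step 7
Reactants: 11 2-bromo-4,6-dihydroxybenzaldehyde
Product: 12 2,4-bis(benzyloxy)-6-bromobenzaldehyde
Conditions: BnBr (2.4 equiv), K2CO3, DMF, 60 °C
Reagents that add atoms: benzyl bromide BrCc1ccccc1
Why: Double Williamson ether synthesis; warming in DMF is enough to alkylate also the hydrogen-bonded hydroxyl ortho to the formyl group.

Step 8
Reactants: 12 2,4-bis(benzyloxy)-6-bromobenzaldehyde
Product: 13 2,4-bis(benzyloxy)-6-bromobenzoic acid
Conditions: NaClO2, NaH2PO4, 2-methyl-2-butene, t-BuOH–THF–H2O, rt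
Reagents that add atoms: sodium chlorite [Na+].[O-]Cl=O
Why: Pinnick oxidation converts hindered, electron-rich benzaldehydes to the acids under buffered conditions, with 2-methyl-2-butene trapping hypochlorous acid before it can chlorinate ring A.

Step 9
Reactants: 13 2,4-bis(benzyloxy)-6-bromobenzoic acid
Product: 14 2,4-bis(benzyloxy)-6-bromobenzoyl chloride
Conditions: (COCl)2, DMF (cat.), CH2Cl2, 0 °C to rt; evaporate
Reagents that add atoms: oxalyl chloride O=C(Cl)C(=O)Cl
Why: Standard acid chloride formation with oxalyl chloride under DMF catalysis, mild enough for aryl benzyl ethers and giving only gaseous side products.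

Step 10
Reactants: 8 the ethyl arylacetate bearing unit 1; 14 2,4-bis(benzyloxy)-6-bromobenzoyl chloride
Product: 15 ethyl 3-[2,4-bis(benzyloxy)-6-bromophenyl]-2-{2-(benzyloxy)-5-[5-(benzyloxy)-7-methoxy-4-oxo-4H-chromen-2-yl]phenyl}-3-oxopropanoate (racemic)
Conditions: 8, LiHMDS (2.2 equiv), THF, −78 °C; then 14, −78 to 0 °C; aq. NH4Cl
Reagents that add atoms: none
Why: Crossed Claisen-type C-acylation of a preformed ester lithium enolate with a non-enolisable acyl chloride, driven on by deprotonation of the β-keto ester with the second equivalent of base; it makes the side chain the nucleophile so that no Lewis acid ever meets the ethers, and the new stereocentre at C2 is racemic, epimerisable and removed in step 11.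

Step 11
Reactants: 15 the α-aryl β-keto ester
Product: 16 2-{4-(benzyloxy)-3-[2-(2,4-bis(benzyloxy)-6-bromophenyl)-2-oxoethyl]phenyl}-5-(benzyloxy)-7-methoxy-4H-chromen-4-one (the 2-bromodeoxybenzoin)
Conditions: LiCl, H2O, DMSO, 135 °C
Reagents that add atoms: none
Why: Krapcho dealkoxycarbonylation removes the ester of a β-keto ester under neutral conditions, the doubly ortho-substituted aryl ketone being shielded from retro-Claisen attack by water.

Step 12
Reactants: 16 the 2-bromodeoxybenzoin; 17 4-(benzyloxy)benzoyl chloride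
Product: 18 1-[2,4-bis(benzyloxy)-6-bromophenyl]-2-{2-(benzyloxy)-5-[5-(benzyloxy)-7-methoxy-4-oxo-4H-chromen-2-yl]phenyl}-3-[4-(benzyloxy)phenyl]propane-1,3-dione (racemic)
Conditions: 16, LiHMDS (2.2 equiv), toluene–THF, −78 to 0 °C; then 17, 0 °C; aq. NH4Cl
Reagents that add atoms: none
Why: C-Acylation of a ketone lithium enolate with an acyl chloride in a weakly polar medium, a known direct route to 1,3-diketones including 1,2,3-triaryl ones; the second equivalent of base traps the product as its stabilised enolate, any enol ester formed at oxygen can still pass its acyl group to remaining enolate, and the new C2 stereocentre is racemic, labile and erased in step 13.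

Step 13
Reactants: 18 the 2-aryl-1-(2-bromoaryl)-3-aryl-1,3-diketone
Product: 19 5,7-bis(benzyloxy)-3-{2-(benzyloxy)-5-[5-(benzyloxy)-7-methoxy-4-oxo-4H-chromen-2-yl]phenyl}-2-[4-(benzyloxy)phenyl]-4H-chromen-4-one (penta-O-benzyl ether of the target)
Conditions: CuI (20 mol %), 1,10-phenanthroline (40 mol %), Cs2CO3 (2 equiv), 4 Å molecular sieves, dry degassed dioxane, 100 °C, Ar
Reagents that add atoms: none
Why: Cs2CO3 removes the acidic C3'' proton of 18 and the resulting diketonate binds phenanthroline-ligated monovalent copper, which holds the metal beside the C8a''–Br bond; oxidative addition gives a trivalent aryl copper enolate and C–O reductive elimination joins the oxygen of the 4-(benzyloxy)benzoyl enolate to C8a''. The closest known reaction type is the copper-catalysed intramolecular Ullmann O-arylation of 1-(2-haloaryl)-1,3-diketones, an established entry to chromones and flavones. Ring C of unit 2 closes as a six-membered ring by attack of an enolate oxygen on an sp2 aryl carbon whose leaving bromide lies outside the new ring. No stereocentre is created, and the labile one at C3'' vanishes because this carbon becomes part of the C2''=C3'' double bond. The step needs O-arylation by the distal oxygen only, and the substrate secures it by geometry, since the central carbon or the oxygen of the C4'' carbonyl could reach C8a'' only through a four-membered ring, while every phenol is benzylated and C8a''–Br is the sole carbon–halogen bond. The two benzyloxy groups of ring A stand meta to the bromine and so do not feed electron density into the reacting carbon, whereas the ortho acyl group activates it.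

Step 14
Reactants: 19 the penta-O-benzyl ether
Product: 20 5,7-dihydroxy-3-[2-hydroxy-5-(5-hydroxy-7-methoxy-4-oxo-4H-chromen-2-yl)phenyl]-2-(4-hydroxyphenyl)-4H-chromen-4-one (target CNP0254254.0)
Conditions: H2 (1 atm), 10% Pd/C, THF–MeOH, rt
Reagents that add atoms: none
Why: Catalytic hydrogenolysis cleaves the five benzylic C–O bonds under neutral conditions, while the aryl methyl ether at C7 and the two pyranone rings are inert at ambient pressure and temperature.

Compound list
1 | 3-bromo-4-hydroxybenzaldehyde | O=Cc1ccc(O)c(Br)c1 | starting material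
2 | 4-(benzyloxy)-3-bromobenzaldehyde | O=Cc1ccc(OCc2ccccc2)c(Br)c1 | intermediate
3 | 2',6'-dihydroxy-4'-methoxyacetophenone | CC(=O)c1c(O)cc(OC)cc1O | starting material
4 | 1-[2-(benzyloxy)-6-hydroxy-4-methoxyphenyl]ethan-1-one | CC(=O)c1c(O)cc(OC)cc1OCc1ccccc1 | intermediate
5 | (E)-1-[2-(benzyloxy)-6-hydroxy-4-methoxyphenyl]-3-[4-(benzyloxy)-3-bromophenyl]prop-2-en-1-one | O=C(/C=C/c1ccc(OCc2ccccc2)c(Br)c1)c1c(O)cc(OC)cc1OCc1ccccc1 | intermediate
6 | 5-(benzyloxy)-2-[4-(benzyloxy)-3-bromophenyl]-7-methoxy-4H-chromen-4-one | COc1cc(OCc2ccccc2)c2c(=O)cc(-c3ccc(OCc4ccccc4)c(Br)c3)oc2c1 | intermediate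
7 | (2-ethoxy-2-oxoethyl)zinc bromide | CCOC(=O)C[Zn]Br | starting material
8 | ethyl 2-{2-(benzyloxy)-5-[5-(benzyloxy)-7-methoxy-4-oxo-4H-chromen-2-yl]phenyl}acetate | CCOC(=O)Cc1cc(-c2cc(=O)c3c(OCc4ccccc4)cc(OC)cc3o2)ccc1OCc1ccccc1 | intermediate
9 | 5-bromoresorcinol | Oc1cc(O)cc(Br)c1 | starting material
10 | N-[(2-bromo-4,6-dihydroxyphenyl)methylidene]-N-methylmethanaminium chloride | C[N+](C)=Cc1c(O)cc(O)cc1Br.[Cl-] | intermediate
11 | 2-bromo-4,6-dihydroxybenzaldehyde | O=Cc1c(O)cc(O)cc1Br | intermediate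
12 | 2,4-bis(benzyloxy)-6-bromobenzaldehyde | O=Cc1c(Br)cc(OCc2ccccc2)cc1OCc1ccccc1 | intermediate
13 | 2,4-bis(benzyloxy)-6-bromobenzoic acid | OC(=O)c1c(Br)cc(OCc2ccccc2)cc1OCc1ccccc1 | intermediate
14 | 2,4-bis(benzyloxy)-6-bromobenzoyl chloride | ClC(=O)c1c(Br)cc(OCc2ccccc2)cc1OCc1ccccc1 | intermediate
15 | ethyl 3-[2,4-bis(benzyloxy)-6-bromophenyl]-2-{2-(benzyloxy)-5-[5-(benzyloxy)-7-methoxy-4-oxo-4H-chromen-2-yl]phenyl}-3-oxopropanoate (racemic, labile centre) | CCOC(=O)C(C(=O)c1c(Br)cc(OCc2ccccc2)cc1OCc1ccccc1)c1cc(-c2cc(=O)c3c(OCc4ccccc4)cc(OC)cc3o2)ccc1OCc1ccccc1 | intermediate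
16 | 2-{4-(benzyloxy)-3-[2-(2,4-bis(benzyloxy)-6-bromophenyl)-2-oxoethyl]phenyl}-5-(benzyloxy)-7-methoxy-4H-chromen-4-one | O=C(Cc1cc(-c2cc(=O)c3c(OCc4ccccc4)cc(OC)cc3o2)ccc1OCc1ccccc1)c1c(Br)cc(OCc2ccccc2)cc1OCc1ccccc1 | intermediate
17 | 4-(benzyloxy)benzoyl chloride | ClC(=O)c1ccc(OCc2ccccc2)cc1 | starting material
18 | 1-[2,4-bis(benzyloxy)-6-bromophenyl]-2-{2-(benzyloxy)-5-[5-(benzyloxy)-7-methoxy-4-oxo-4H-chromen-2-yl]phenyl}-3-[4-(benzyloxy)phenyl]propane-1,3-dione (racemic, labile centre) | O=C(c1ccc(OCc2ccccc2)cc1)C(C(=O)c1c(Br)cc(OCc2ccccc2)cc1OCc1ccccc1)c1cc(-c2cc(=O)c3c(OCc4ccccc4)cc(OC)cc3o2)ccc1OCc1ccccc1 | intermediate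
19 | 5,7-bis(benzyloxy)-3-{2-(benzyloxy)-5-[5-(benzyloxy)-7-methoxy-4-oxo-4H-chromen-2-yl]phenyl}-2-[4-(benzyloxy)phenyl]-4H-chromen-4-one | COc1cc(OCc2ccccc2)c2c(=O)cc(-c3ccc(OCc4ccccc4)c(-c4c(-c5ccc(OCc6ccccc6)cc5)oc5cc(OCc6ccccc6)cc(OCc6ccccc6)c5c4=O)c3)oc2c1 | intermediate
20 | 5,7-dihydroxy-3-[2-hydroxy-5-(5-hydroxy-7-methoxy-4-oxo-4H-chromen-2-yl)phenyl]-2-(4-hydroxyphenyl)-4H-chromen-4-one | COc1cc(O)c2c(=O)cc(-c3ccc(O)c(-c4c(-c5ccc(O)cc5)oc5cc(O)cc(O)c5c4=O)c3)oc2c1 | target

Total step count: 14.
Longest linear sequence: 9 steps (steps 1, 3, 4, 5, 10, 11, 12, 13, 14 from 1). The branches from 3 (steps 2, 3, 4, 5, 10–14) and from 9 (steps 6–14) are equally long.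

Steps most likely to fail

Step 13. Carbonate-induced retro-Claisen fragmentation of the crowded diketonate, or reductive loss of bromine, may outrun C–O bond formation. The fallback closes ring C by carbonyl condensation instead of aryl C–O coupling.
- It sets out from 16. Miyaura borylation (B2pin2, Pd(dppf)Cl2, KOAc, dioxane, 90 °C) should give the aryl pinacol boronate F1.
- Oxidation (NaBO3·4H2O, THF–H2O, rt) should give the 2-hydroxydeoxybenzoin F2.
- O-Aroylation with 17 (Et3N, DMAP, CH2Cl2) should give the aryl ester F3.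
- A Baker–Venkataraman acyl shift (LiHMDS, THF, −20 °C) hands the acyl group to carbon intramolecularly to give the 2-hydroxyaryl diketone F4.
- Cyclodehydration (NaOAc, AcOH, 90 °C) brings the sequence back to the route at 19.

Step 12. Acylation at the enolate oxygen instead of carbon, or stalling at the crowded carbon, may erode the supply of the diketone.
- The fallback sets out from 16. Aldol addition of its lithium enolate (LiHMDS, THF, −78 °C, cold AcOH quench) to commercial 4-(benzyloxy)benzaldehyde (O=Cc1ccc(OCc2ccccc2)cc1) should give the β-hydroxy ketone F5 as a mixture of diastereomers. In this addition only carbon can bond productively.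
- Oxidation with Dess–Martin periodinane (NaHCO3, CH2Cl2, rt) erases the carbinol centre and returns to the route at 18.

Step 10. Slow attack on the doubly ortho-substituted acyl chloride may let self-condensation of the ester enolate, or consumption of the acyl chloride by the amide base, take over.
- The fallback sets out from 8 and aldehyde 12, which makes steps 8 and 9 unnecessary. Aldol addition of the lithium enolate of 8 (LiHMDS, THF, −78 °C) to 12 should give the β-hydroxy ester F6 as a mixture of diastereomers.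
- Dess–Martin oxidation (CH2Cl2, rt) returns to the route at 15.

Further compounds
F1 | step 13 | 2-{4-(benzyloxy)-3-[2-(2,4-bis(benzyloxy)-6-(4,4,5,5-tetramethyl-1,3,2-dioxaborolan-2-yl)phenyl)-2-oxoethyl]phenyl}-5-(benzyloxy)-7-methoxy-4H-chromen-4-one | O=C(Cc1cc(-c2cc(=O)c3c(OCc4ccccc4)cc(OC)cc3o2)ccc1OCc1ccccc1)c1c(B2OC(C)(C)C(C)(C)O2)cc(OCc2ccccc2)cc1OCc1ccccc1
F2 | step 13 | 2-{4-(benzyloxy)-3-[2-(2,4-bis(benzyloxy)-6-hydroxyphenyl)-2-oxoethyl]phenyl}-5-(benzyloxy)-7-methoxy-4H-chromen-4-one | O=C(Cc1cc(-c2cc(=O)c3c(OCc4ccccc4)cc(OC)cc3o2)ccc1OCc1ccccc1)c1c(O)cc(OCc2ccccc2)cc1OCc1ccccc1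
F3 | step 13 | 3,5-bis(benzyloxy)-2-(2-{2-(benzyloxy)-5-[5-(benzyloxy)-7-methoxy-4-oxo-4H-chromen-2-yl]phenyl}acetyl)phenyl 4-(benzyloxy)benzoate | O=C(Cc1cc(-c2cc(=O)c3c(OCc4ccccc4)cc(OC)cc3o2)ccc1OCc1ccccc1)c1c(OC(=O)c2ccc(OCc3ccccc3)cc2)cc(OCc2ccccc2)cc1OCc1ccccc1
F4 | step 13 | 1-[2,4-bis(benzyloxy)-6-hydroxyphenyl]-2-{2-(benzyloxy)-5-[5-(benzyloxy)-7-methoxy-4-oxo-4H-chromen-2-yl]phenyl}-3-[4-(benzyloxy)phenyl]propane-1,3-dione | O=C(c1ccc(OCc2ccccc2)cc1)C(C(=O)c1c(O)cc(OCc2ccccc2)cc1OCc1ccccc1)c1cc(-c2cc(=O)c3c(OCc4ccccc4)cc(OC)cc3o2)ccc1OCc1ccccc1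
F5 | step 12 | 1-[2,4-bis(benzyloxy)-6-bromophenyl]-2-{2-(benzyloxy)-5-[5-(benzyloxy)-7-methoxy-4-oxo-4H-chromen-2-yl]phenyl}-3-[4-(benzyloxy)phenyl]-3-hydroxypropan-1-one (diastereomer mixture, racemic) | OC(c1ccc(OCc2ccccc2)cc1)C(C(=O)c1c(Br)cc(OCc2ccccc2)cc1OCc1ccccc1)c1cc(-c2cc(=O)c3c(OCc4ccccc4)cc(OC)cc3o2)ccc1OCc1ccccc1
F6 | step 10 | ethyl 3-[2,4-bis(benzyloxy)-6-bromophenyl]-2-{2-(benzyloxy)-5-[5-(benzyloxy)-7-methoxy-4-oxo-4H-chromen-2-yl]phenyl}-3-hydroxypropanoate (diastereomer mixture, racemic) | CCOC(=O)C(C(O)c1c(Br)cc(OCc2ccccc2)cc1OCc1ccccc1)c1cc(-c2cc(=O)c3c(OCc4ccccc4)cc(OC)cc3o2)ccc1OCc1ccccc1
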